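Abbreviations: TBS = tert-butyldimethylsilyl; prenyl = 3-methylbut-2-en-1-yl; Ts = 4-methylbenzenesulfonyl; "ring B aryl" = 2-(TBS-oxymethyl)-4-methoxy-6-(prenyloxy)phenyl.

## The problem

The target is a diaryl ether of two 1,2,4,6-tetrasubstituted benzene rings. Ring A is a methyl benzoate (C1, ester carbon C7) with a prenyloxy group at C2, a methyl at C4 and the ether oxygen at C6. Ring B carries the ether oxygen at C1', a hydroxymethyl at C2', a methoxy at C4' and a second prenyloxy group at C6'. The ether oxygen is flanked by three ortho substituents (the ester on ring A, CH2OH and O-prenyl on ring B), and the ring B phenol is electron-rich and 2,6-disubstituted, so a late aryl carbon–oxygen coupling would be the weakest step of a conventional plan. There is no stereocentre; the task is regiochemical: six heteroatom substituents must each reach the right carbon, with prenyl ethers on both rings.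

The aryl prenyl ethers do not tolerate acid, hydrogenation or temperatures near 150 °C (Claisen rearrangement). The benzylic alcohol sits on an electron-rich ring next to the ether oxygen and must be masked whenever an electrophilic carbon is nearby. The ester lies between two oxygens and is easier to carry through than to install late.

The feature that opens the structure is the run C1–C2–C3–C4 of ring A (ester on C1, oxygen on C2, methyl on C4). It is the C3–C4–C5–C6 diene of a 3-carbomethoxy-4-oxy-6-methyl-2-pyrone. The remaining C5–C6 pair, with the aryloxy group on C6, is a two-carbon unit at the alkyne oxidation level, an aryl ethynyl ether. Carbon dioxide is the only loss.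

## Retrosynthesis

**Silyl ether.** Target 22 is traced to its silyl ether 21 by cutting only O–Si. The benzylic oxygen has to be masked throughout, because a free ortho-hydroxymethyl group would add to the ynol ether carbon of 17 and close a benzodioxine. TBS is chosen because it should survive n-BuLi, K2CO3 and Mg in methanol and is removed by fluoride without touching the prenyl ethers.

**Ring A prenyl ether.** 21 is cut at the O–CH2 bond on C2 to give phenol 20 and prenyl bromide 9, and 20 is traced to tosylate 19 by an S–O cut. The prenyl group is introduced late because the C2 oxygen must be acceptor-substituted during the cycloaddition. A 4-alkoxy pyrone is a vinylogous carbonate and a poor electron-poor diene, whereas a sulfonate keeps the LUMO low and is later removed cleanly. The forward steps are a reductive S–O cleavage and a Williamson alkylation of a salicylate phenol.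

**Ring A (key cut).** In 19 the bonds C4–C5 and C1–C6 are cut and carbon dioxide is put back as a lactone bridge between C1 and C4, which leads to pyrone tosylate 5 and aryl ethynyl ether 17. The neighbouring cuts are less attractive. Cutting the C6–O bond asks for a tri-ortho-substituted aryl ether coupling. Cutting C1–C2 and C5–C6 puts the ester on the alkyne and makes it a push–pull dienophile. Here the ester sits on the diene, where it activates. The two precursors are a small pyrone and an aryl ether of acetylene. The forward reaction has to be regioselective (aryloxy ortho to the ester) and has to run below the temperature of prenyl ether Claisen rearrangement.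

**Pyrone.** 5 is the tosylate of the vinylogous acid 4. 4 is cut at C3–C4 and at the lactone O–C2 bond to give dimethyl malonate 1 and diketene 2, through the open acetoacetylmalonate 3. The ester carbon comes in with the malonate. Acylating a preformed 4-hydroxypyrone at C3 was rejected because O-acylation competes there.

**Ynol ether.** 17 is cut at the O–C(sp) bond. It comes from the (E)-1,2-dichlorovinyl ether 14 by elimination and lithium–chlorine exchange (through 15 and 16), and 14 comes from phenol 12 and trichloroethylene 13. The hindered phenoxide of 12 only has to add to a small, linear electrophile.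

**Ring B phenol.** 12 is the mono-silyl ether of diol 11, the borohydride reduction product of salicylaldehyde 10. 10 is cut at the C6' prenyl ether to catechol aldehyde 8 and 9; its dianion should alkylate at the oxygen that is not conjugated to the formyl group. 8 comes from dimethoxy phenol 7 by chelation-directed removal of the methyl group next to the free hydroxyl. 7 comes from commercial 5-bromo-2-hydroxy-3-methoxybenzaldehyde 6 by copper-catalysed methoxylation; the bromine of 6 marks the C4' oxygen and the formyl carbon is the future CH2OH.

## Roads not taken

**Alternative 1:** Ring B is built as a spiro ring on C2 of coumaranone A2 (4-benzyloxy-6-methylbenzofuran-3(2H)-one) by a double conjugate addition to the cross-conjugated diynone A3 under catalytic KOC(CH3)3. This forms C1'–C2' and C1'–C6' and gives the racemic spiro grisadienone A1. The furanone oxygen of A2 is already the diaryl ether oxygen, and the ketone carbon becomes C7 after a later methoxide-induced cleavage of the bond to the spiro carbon, which aromatizes ring B.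

- Merits: the diaryl ether never has to be made by coupling, two bonds form in one step, and both prenyl groups could be introduced together at the end.
- Weak points: A3 carries a benzyl alkynyl ether, a thermally labile group. Its oxygen-bearing alkyne terminus is a deactivated acceptor, yet the second, ring-closing addition must attack exactly there and create a quaternary carbon. After A1, five operations remain (fragmentation, O-methylation at C4', removal of two benzyl groups, double prenylation, desilylation). The hydrogenolysis has to spare a benzylic silyl ether on an electron-rich ring. A stereocentre is made only to be destroyed.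
- Comparison: it avoids the terminal ynol ether and a heated cycloaddition, and it prenylates once rather than twice. The chosen plan offers three instead of five steps after the key step, no hydrogenolysis, and a cycloaddition in which both partners react in their natural polarity.

**Alternative 2:** Ring A is cut at C1–C2 and C5–C6. The methyl 3-aryloxypropiolate A4 (from acetylide 16 and methyl chloroformate) would react with 1,1-bis(trimethylsilyloxy)-3-methylbuta-1,3-diene A5 in a normal-demand Diels–Alder reaction. Loss of trimethylsilanol aromatizes the adduct to phenol A6, which is identical with 20.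

- Merits: the regiochemistry is matched (nucleophilic diene terminus to the aryloxy-bearing carbon). The free C2 phenol is obtained directly, so no sulfonate has to be removed and one step is saved. The acetylide is trapped in the flask, so no terminal ynol ether is handled.
- Weak points: A4 is a push–pull alkyne. The aryloxy group donates into the ester and raises the LUMO, so higher temperatures are likely, which brings the prenyl ether Claisen rearrangement closer. A5 is moisture-sensitive and can give open-chain conjugate adducts.
- Comparison: this road is one step shorter and is kept as the fallback for the key step. The chosen plan is preferred because the ester and the sulfonate activate the diene rather than a deactivated dienophile, and because the loss of carbon dioxide makes the ring formation irreversible.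

**Alternative 3:** Ring A is kept intact and the C6–O and C1–C7 bonds are made in one step. CsF converts the silyl triflate A7 into the 3-alkoxy aryne A8 (triple bond C1–C6). The phenoxide of 12 adds at C6, and the C1 aryl anion is captured by carbon dioxide to give acid A9. No ring is closed.

- Merits: it is the most convergent road. Both prenyl groups are in place, and only esterification and desilylation follow. The regiochemistry of addition to a 3-alkoxy aryne (nucleophile at the distal carbon) is reliable.
- Weak points: three-component aryne couplings with carbon dioxide are established for nitrogen nucleophiles much more than for hindered phenoxides. The phenol can protonate the aryl anion and give the ether without the carboxyl group. Fluoride threatens the silyl ether. The prenyl ether next to the aryne offers an intramolecular ene pathway. A7 needs several steps with a regiocontrolled silylation.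
- Comparison: on paper this is the shortest route after the key step. The chosen plan is preferred because its cycloaddition belongs to a known reaction type and uses no fluoride before the last step.

Key step: step 10

Assumption: the terminal aryl ethynyl ether 17 is taken to survive a rapid non-acidic work-up and immediate use, since an aryl group on oxygen offers no β-hydrogen for the retro-ene fragmentation that limits alkyl ethynyl ethers.

## Route

Step 1
Reactants: 1 dimethyl malonate; 2 diketene (4-methyleneoxetan-2-one)
Product: 4 methyl 4-hydroxy-6-methyl-2-oxo-2H-pyran-3-carboxylate, via dimethyl acetoacetylmalonate 3 (not isolated)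
Conditions: NaH, THF, 0 °C; diketene, 0 °C → rt; then 2 M HCl, 40 °C
Reagents that add atoms: none
Why: C-acylation of the sodium malonate enolate by ring opening of diketene (acetoacetylation) should give 3, whose ketone enol lactonizes onto a malonate ester with loss of methanol on acidification; this is the established construction of 3-alkoxycarbonyl-4-hydroxy-6-methyl-2-pyrones.

Step 2
Reactants: 4 methyl 4-hydroxy-6-methyl-2-oxo-2H-pyran-3-carboxylate
Product: 5 methyl 6-methyl-2-oxo-4-(tosyloxy)-2H-pyran-3-carboxylate
Conditions: TsCl, Et3N, CH2Cl2, 0 °C → rt
Reagents that add atoms: 4-methylbenzenesulfonyl chloride, Cc1ccc(cc1)S(=O)(=O)Cl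
Why: O-sulfonylation of a vinylogous acid at the C4 oxygen, as is routine for 4-hydroxy-6-methyl-2-pyrones; the product should be an isolable 4-sulfonyloxy pyrone.

Step 3
Reactants: 6 5-bromo-2-hydroxy-3-methoxybenzaldehyde
Product: 7 2-hydroxy-3,5-dimethoxybenzaldehyde
Conditions: NaOMe, CuBr (10 mol %), MeOH/DMF, 100 °C; then aq. HCl
Reagents that add atoms: sodium methoxide, [Na+].[O-]C
Why: Ullmann-type copper-catalysed methoxylation of an aryl bromide, the standard bromine-to-methoxy exchange on bromovanillin-type phenolic aldehydes; the phenoxide and the aldehyde are tolerated.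

Step 4
Reactants: 7 2-hydroxy-3,5-dimethoxybenzaldehyde
Product: 8 2,3-dihydroxy-5-methoxybenzaldehyde
Conditions: AlCl3, pyridine, CH2Cl2, 40 °C; then 2 M HCl
Reagents that add atoms: none
Why: Chelation-directed O-demethylation: aluminium bound to the C2 phenoxide coordinates the neighbouring C3 methoxy oxygen and activates only that methyl group for SN2 removal by pyridine, while the C5 methyl ether has no anchoring neighbour and should remain.

Step 5
Reactants: 8 2,3-dihydroxy-5-methoxybenzaldehyde; 9 prenyl bromide (1-bromo-3-methylbut-2-ene)
Product: 10 2-hydroxy-5-methoxy-3-(prenyloxy)benzaldehyde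
Conditions: NaH (2.2 equiv), DMSO, rt; prenyl bromide (1.0 equiv), rt; then 1 M HCl
Reagents that add atoms: none
Why: Regioselective Williamson alkylation of the catechol dianion: the C2 oxide is delocalized into the ortho formyl group, so the C3 oxide is the more nucleophilic and should take the single equivalent of halide, as known for 2,3-dihydroxybenzaldehydes.

Step 6
Reactants: 10 2-hydroxy-5-methoxy-3-(prenyloxy)benzaldehyde
Product: 11 2-(hydroxymethyl)-4-methoxy-6-(prenyloxy)phenol
Conditions: NaBH4, MeOH, 0 °C
Reagents that add atoms: none
Why: Borohydride reduction of an aryl aldehyde; the prenyl ether and the phenol are inert.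

Step 7
Reactants: 11 2-(hydroxymethyl)-4-methoxy-6-(prenyloxy)phenol
Product: 12 2-(TBS-oxymethyl)-4-methoxy-6-(prenyloxy)phenol
Conditions: TBSCl (1.05 equiv), imidazole, CH2Cl2, 0 °C
Reagents that add atoms: tert-butyldimethylsilyl chloride, CC(C)(C)[Si](C)(C)Cl
Why: Selective silylation of a primary alcohol in the presence of a 2,6-disubstituted phenol; the alkyl silyl ether is also the thermodynamically preferred site.

Step 8
Reactants: 12 2-(TBS-oxymethyl)-4-methoxy-6-(prenyloxy)phenol; 13 trichloroethylene
Product: 14 (E)-1,2-dichloroethenyl ring B aryl ether
Conditions: K2CO3, DMF, 70 °C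
Reagents that add atoms: none
Why: Base-mediated conversion of a phenol into its 1,2-dichlorovinyl ether: trichloroethylene loses HCl to dichloroacetylene, to which the phenoxide adds in anti fashion to give the E ether; the electrophile is small enough for the hindered phenoxide.

Step 9
Reactants: 14 (E)-1,2-dichloroethenyl ring B aryl ether
Product: 17 ethynyl ring B aryl ether, via chloroethynyl ether 15 (not isolated), via lithium acetylide 16 (not isolated)
Conditions: n-BuLi (3 equiv), THF, −78 → −40 °C; then MeOH, −78 °C
Reagents that add atoms: none
Why: Established ynol ether synthesis from dichlorovinyl ethers: deprotonation and β-elimination of LiCl give 15, lithium–chlorine exchange gives 16, and protonation at low temperature should release 17, which is used at once.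

Step 10
Reactants: 5 methyl 6-methyl-2-oxo-4-(tosyloxy)-2H-pyran-3-carboxylate; 17 ethynyl ring B aryl ether
Product: 19 methyl 2-(ring B aryloxy)-4-methyl-6-(tosyloxy)benzoate, via bridged lactone 18 (not isolated)
Conditions: toluene, 90 °C, sealed tube, argon (17 in slight excess)
Reagents that add atoms: none
Why: Pyrone 5, whose LUMO is lowered by the C3 ester and the C4 sulfonate, should act as the electron-poor diene and ynol ether 17 as the electron-rich 2π partner in a thermal inverse-electron-demand [4+2] cycloaddition. Bond formation is asynchronous: the nucleophilic terminal CH of 17 bonds to the δ-electrophilic pyrone C6 (target C4–C5) and the oxygen-bearing alkyne carbon closes onto pyrone C3 (target C1–C6), giving the 2-oxabicyclo[2.2.2]octadienone 18. 18 then expels carbon dioxide by a retro-[4+2] step, so the benzene ring appears without any oxidation or elimination. The closest known reaction type is the cycloaddition of 3-carbomethoxy-2-pyrones with ketene acetals, ynamines and alkoxyalkynes to give ortho-heteroatom-substituted benzoates. Ring A is closed by an intermolecular cycloaddition in which both new ring bonds form in the same step, not by cyclization of a chain. No stereocentre results: the two bridgehead centres of 18 form as a racemate and vanish on decarboxylation. The step needs regioselectivity (aryloxy ortho to the ester), which the matched polarization of both partners secures, and a cycloaddition can only engage the diene termini C3 and C6, which disfavours attack at the sulfonate-bearing C4. The temperature stays well below that of aryl prenyl ether Claisen rearrangement, and the silyl ether prevents addition of the benzylic oxygen to the ynol ether.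

Step 11
Reactants: 19 methyl 2-(ring B aryloxy)-4-methyl-6-(tosyloxy)benzoate
Product: 20 methyl 2-(ring B aryloxy)-6-hydroxy-4-methylbenzoate
Conditions: Mg turnings, MeOH, rt; then aq. NH4Cl
Reagents that add atoms: none
Why: Reductive S–O cleavage of an aryl tosylate by electron transfer from magnesium in methanol, a known chemoselective detosylation; the methyl ester is degenerate towards methoxide, and the silyl ether, the diaryl ether and the isolated alkenes should not be reduced.

Step 12
Reactants: 20 methyl 2-(ring B aryloxy)-6-hydroxy-4-methylbenzoate; 9 prenyl bromide (1-bromo-3-methylbut-2-ene)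
Product: 21 methyl 2-(ring B aryloxy)-4-methyl-6-(prenyloxy)benzoate
Conditions: K2CO3, DMF, 40 °C
Reagents that add atoms: none
Why: Williamson O-alkylation of the only acidic site, a salicylate phenol, by SN2 displacement on a primary allylic bromide.

Step 13
Reactants: 21 methyl 2-(ring B aryloxy)-4-methyl-6-(prenyloxy)benzoate
Product: 22 methyl 2-[2-(hydroxymethyl)-4-methoxy-6-(prenyloxy)phenoxy]-4-methyl-6-(prenyloxy)benzoate (CNP0561346.0)
Conditions: TBAF, AcOH, THF, 0 °C → rt
Reagents that add atoms: none
Why: Fluoride cleavage of a primary silyl ether; the acetic acid buffer keeps the liberated alkoxide protonated so that it cannot attack the ester, and the prenyl ethers are untouched.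

## Compound list

1 | dimethyl malonate | COC(=O)CC(=O)OC | starting material
2 | diketene (4-methyleneoxetan-2-one) | C=C1CC(=O)O1 | starting material
3 | dimethyl 2-(3-oxobutanoyl)malonate | COC(=O)C(C(=O)OC)C(=O)CC(C)=O | intermediate (not isolated)
4 | methyl 4-hydroxy-6-methyl-2-oxo-2H-pyran-3-carboxylate | COC(=O)C1=C(O)C=C(C)OC1=O | intermediate
5 | methyl 6-methyl-2-oxo-4-(tosyloxy)-2H-pyran-3-carboxylate | COC(=O)C1=C(OS(=O)(=O)c2ccc(C)cc2)C=C(C)OC1=O | intermediate
6 | 5-bromo-2-hydroxy-3-methoxybenzaldehyde | COc1cc(Br)cc(C=O)c1O | starting material
7 | 2-hydroxy-3,5-dimethoxybenzaldehyde | COc1cc(OC)c(O)c(C=O)c1 | intermediate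
8 | 2,3-dihydroxy-5-methoxybenzaldehyde | COc1cc(O)c(O)c(C=O)c1 | intermediate
9 | prenyl bromide (1-bromo-3-methylbut-2-ene) | CC(C)=CCBr | starting material
10 | 2-hydroxy-5-methoxy-3-[(3-methylbut-2-en-1-yl)oxy]benzaldehyde | COc1cc(OCC=C(C)C)c(O)c(C=O)c1 | intermediate
11 | 2-(hydroxymethyl)-4-methoxy-6-[(3-methylbut-2-en-1-yl)oxy]phenol | COc1cc(OCC=C(C)C)c(O)c(CO)c1 | intermediate
12 | 2-{[tert-butyl(dimethyl)silyl]oxymethyl}-4-methoxy-6-[(3-methylbut-2-en-1-yl)oxy]phenol | COc1cc(OCC=C(C)C)c(O)c(CO[Si](C)(C)C(C)(C)C)c1 | intermediate
13 | trichloroethylene | ClC=C(Cl)Cl | starting material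
14 | (E)-1,2-dichloroethenyl 2-(TBS-oxymethyl)-4-methoxy-6-(prenyloxy)phenyl ether | Cl/C=C(/Cl)Oc1c(CO[Si](C)(C)C(C)(C)C)cc(OC)cc1OCC=C(C)C | intermediate
15 | chloroethynyl 2-(TBS-oxymethyl)-4-methoxy-6-(prenyloxy)phenyl ether | ClC#COc1c(CO[Si](C)(C)C(C)(C)C)cc(OC)cc1OCC=C(C)C | intermediate (not isolated)
16 | lithium 2-[2-(TBS-oxymethyl)-4-methoxy-6-(prenyloxy)phenoxy]acetylide | [Li]C#COc1c(CO[Si](C)(C)C(C)(C)C)cc(OC)cc1OCC=C(C)C | intermediate (not isolated)
17 | ethynyl 2-(TBS-oxymethyl)-4-methoxy-6-(prenyloxy)phenyl ether | C#COc1c(CO[Si](C)(C)C(C)(C)C)cc(OC)cc1OCC=C(C)C | intermediate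
18 | methyl 8-[2-(TBS-oxymethyl)-4-methoxy-6-(prenyloxy)phenoxy]-1-methyl-3-oxo-5-(tosyloxy)-2-oxabicyclo[2.2.2]octa-5,7-diene-4-carboxylate (racemic; the bridge fixes the relative configuration of the two bridgeheads) | COC(=O)C12C(=O)OC(C)(C=C1OS(=O)(=O)c1ccc(C)cc1)C=C2Oc1c(CO[Si](C)(C)C(C)(C)C)cc(OC)cc1OCC=C(C)C | intermediate (not isolated)
19 | methyl 2-[2-(TBS-oxymethyl)-4-methoxy-6-(prenyloxy)phenoxy]-4-methyl-6-(tosyloxy)benzoate | COC(=O)c1c(OS(=O)(=O)c2ccc(C)cc2)cc(C)cc1Oc1c(CO[Si](C)(C)C(C)(C)C)cc(OC)cc1OCC=C(C)C | intermediate
20 | methyl 2-[2-(TBS-oxymethyl)-4-methoxy-6-(prenyloxy)phenoxy]-6-hydroxy-4-methylbenzoate | COC(=O)c1c(O)cc(C)cc1Oc1c(CO[Si](C)(C)C(C)(C)C)cc(OC)cc1OCC=C(C)C | intermediate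
21 | methyl 2-[2-(TBS-oxymethyl)-4-methoxy-6-(prenyloxy)phenoxy]-4-methyl-6-(prenyloxy)benzoate | COC(=O)c1c(OCC=C(C)C)cc(C)cc1Oc1c(CO[Si](C)(C)C(C)(C)C)cc(OC)cc1OCC=C(C)C | intermediate
22 | methyl 2-[2-(hydroxymethyl)-4-methoxy-6-(prenyloxy)phenoxy]-4-methyl-6-(prenyloxy)benzoate (CNP0561346.0) | COC(=O)c1c(OCC=C(C)C)cc(C)cc1Oc1c(CO)cc(OC)cc1OCC=C(C)C | target

## Step count and risks

Total step count: 13. Longest linear sequence: 11 steps (steps 3–13, from 6 to 22); the pyrone branch (steps 1–2) joins at step 10.

Least certain steps:

**Step 10 (key step).** The cycloaddition may be slow, because an aryloxy alkyne is a weaker donor than an alkoxy alkyne and the pyrone terminus C6 carries a methyl group. Prolonged heating would then allow oligomerization of the ynol ether. Conjugate addition at C4 with loss of the sulfonate could also compete.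

Fallback (from 14, rejoining at 20): dichlorovinyl ether 14 is treated with n-BuLi as in step 9 and the acetylide 16 is trapped with methyl chloroformate to give methyl 3-(ring B aryloxy)prop-2-ynoate F1. F1 is heated in toluene with 1,1-bis(trimethylsilyloxy)-3-methylbuta-1,3-diene F2, made from 3-methylbut-2-enoic acid with lithium diisopropylamide and chlorotrimethylsilane. The normal-demand Diels–Alder adduct should lose trimethylsilanol to give the aryl trimethylsilyl ether F3, and a methanolic work-up should give phenol 20. This replaces steps 10 and 11.

**Step 9.** The terminal ynol ether may be lost during work-up and concentration by hydration to the aryl acetate or by oligomerization. The excess n-BuLi may also metalate the benzylic or allylic ether positions.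

Fallback (from 12, rejoining at 21): the ynol ether is avoided altogether. Commercial methyl 2,6-dihydroxy-4-methylbenzoate is mono-prenylated (prenyl bromide 9, K2CO3, acetone) to methyl 2-hydroxy-4-methyl-6-(prenyloxy)benzoate F4. F4 is converted with triflic anhydride and pyridine into methyl 4-methyl-2-(prenyloxy)-6-(trifluoromethylsulfonyloxy)benzoate F5. F5 is coupled with phenol 12 under palladium catalysis (Pd(OAc)2, 2-di-tert-butylphosphino-2',4',6'-triisopropylbiphenyl, K3PO4, toluene, 100 °C) to give 21. This is shorter, but it relies on exactly the hindered aryl carbon–oxygen coupling that the main plan was designed to avoid, so it is held in reserve.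

**Step 4.** Demethylation may be incomplete, or selectivity between the two methyl ethers may be lost if the reaction is pushed, giving over-demethylation at C5.

Fallback (from 6, rejoining at 10): the order is changed so that only one methyl ether is ever present. 6 is demethylated with BBr3 (CH2Cl2, −78 → 0 °C) to 5-bromo-2,3-dihydroxybenzaldehyde F6. F6 is prenylated at the C3 oxygen through its dianion (NaH, DMSO, prenyl bromide 9) to 5-bromo-2-hydroxy-3-(prenyloxy)benzaldehyde F7. The bromine is then exchanged for methoxy (NaOMe, CuBr, MeOH/DMF, 100 °C) to give 10.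

**Step 11.** Electron transfer to the hindered sulfonate next to the ester may be slow. Extended exposure to magnesium methoxide may then cause loss of the silyl group.

Fallback (from 4, rejoining at 20): a sulfonate that is removed by a different mechanism is used. 4 is sulfonylated with 2-nitrobenzenesulfonyl chloride and Et3N to methyl 6-methyl-4-[(2-nitrophenyl)sulfonyloxy]-2-oxo-2H-pyran-3-carboxylate F8. The cycloaddition with 17 is run as in step 10 to give methyl 2-(ring B aryloxy)-4-methyl-6-[(2-nitrophenyl)sulfonyloxy]benzoate F9. The sulfonate is then removed with thiophenol and K2CO3 in DMF at room temperature (ipso substitution on the nitroarene) to release 20.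

## Further compounds

F1 | step 10 | methyl 3-[2-(TBS-oxymethyl)-4-methoxy-6-(prenyloxy)phenoxy]prop-2-ynoate | COC(=O)C#COc1c(CO[Si](C)(C)C(C)(C)C)cc(OC)cc1OCC=C(C)C
F2 | step 10 | 1,1-bis(trimethylsilyloxy)-3-methylbuta-1,3-diene | C=C(C)C=C(O[Si](C)(C)C)O[Si](C)(C)C
F3 | step 10 | methyl 2-[2-(TBS-oxymethyl)-4-methoxy-6-(prenyloxy)phenoxy]-4-methyl-6-(trimethylsilyloxy)benzoate | COC(=O)c1c(O[Si](C)(C)C)cc(C)cc1Oc1c(CO[Si](C)(C)C(C)(C)C)cc(OC)cc1OCC=C(C)C
F4 | step 9 | methyl 2-hydroxy-4-methyl-6-[(3-methylbut-2-en-1-yl)oxy]benzoate | COC(=O)c1c(O)cc(C)cc1OCC=C(C)C
F5 | step 9 | methyl 4-methyl-2-[(3-methylbut-2-en-1-yl)oxy]-6-(trifluoromethylsulfonyloxy)benzoate | COC(=O)c1c(OS(=O)(=O)C(F)(F)F)cc(C)cc1OCC=C(C)C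
F6 | step 4 | 5-bromo-2,3-dihydroxybenzaldehyde | O=Cc1cc(Br)cc(O)c1O
F7 | step 4 | 5-bromo-2-hydroxy-3-[(3-methylbut-2-en-1-yl)oxy]benzaldehyde | O=Cc1cc(Br)cc(OCC=C(C)C)c1O
F8 | step 11 | methyl 6-methyl-4-[(2-nitrophenyl)sulfonyloxy]-2-oxo-2H-pyran-3-carboxylate | COC(=O)C1=C(OS(=O)(=O)c2ccccc2[N+](=O)[O-])C=C(C)OC1=O
F9 | step 11 | methyl 2-[2-(TBS-oxymethyl)-4-methoxy-6-(prenyloxy)phenoxy]-4-methyl-6-[(2-nitrophenyl)sulfonyloxy]benzoate | COC(=O)c1c(OS(=O)(=O)c2ccccc2[N+](=O)[O-])cc(C)cc1Oc1c(CO[Si](C)(C)C(C)(C)C)cc(OC)cc1OCC=C(C)C
A1 | alternative 1 | spiro grisadienone with benzyl ethers at ring A C2 and ring B C6' (racemic, one enantiomer drawn) | O=C1c2c(OCc3ccccc3)cc(C)cc2O[C@]12C(CO[Si](C)(C)C(C)(C)C)=CC(=O)C=C2OCc1ccccc1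
A2 | alternative 1 | 4-(benzyloxy)-6-methylbenzofuran-3(2H)-one | O=C1COc2cc(C)cc(OCc3ccccc3)c12
A3 | alternative 1 | 1-(benzyloxy)-5-(tert-butyldimethylsilyloxy)penta-1,4-diyn-3-one | O=C(C#COCc1ccccc1)C#CCO[Si](C)(C)C(C)(C)C
A4 | alternative 2 | methyl 3-[2-(TBS-oxymethyl)-4-methoxy-6-(prenyloxy)phenoxy]prop-2-ynoate | COC(=O)C#COc1c(CO[Si](C)(C)C(C)(C)C)cc(OC)cc1OCC=C(C)C
A5 | alternative 2 | 1,1-bis(trimethylsilyloxy)-3-methylbuta-1,3-diene | C=C(C)C=C(O[Si](C)(C)C)O[Si](C)(C)C
A6 | alternative 2 | methyl 2-[2-(TBS-oxymethyl)-4-methoxy-6-(prenyloxy)phenoxy]-6-hydroxy-4-methylbenzoate | COC(=O)c1c(O)cc(C)cc1Oc1c(CO[Si](C)(C)C(C)(C)C)cc(OC)cc1OCC=C(C)C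
A7 | alternative 3 | 5-methyl-3-[(3-methylbut-2-en-1-yl)oxy]-2-(trimethylsilyl)phenyl trifluoromethanesulfonate | Cc1cc(OCC=C(C)C)c([Si](C)(C)C)c(OS(=O)(=O)C(F)(F)F)c1
A8 | alternative 3 | 5-methyl-3-[(3-methylbut-2-en-1-yl)oxy]benzyne | CC1=CC#CC(OCC=C(C)C)=C1
A9 | alternative 3 | 2-[2-(TBS-oxymethyl)-4-methoxy-6-(prenyloxy)phenoxy]-4-methyl-6-(prenyloxy)benzoic acid | OC(=O)c1c(OCC=C(C)C)cc(C)cc1Oc1c(CO[Si](C)(C)C(C)(C)C)cc(OC)cc1OCC=C(C)C
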